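**Retrosynthetic overview**
1. Target 22 comes from its 2-(trimethylsilyl)ethyl ester 21. C13 is set by ligand-controlled copper hydride reduction of E-enoate 20. C8=CH2 and C13=C14 both come from diketone 18.
2. Key disconnection C9–C11: intermolecular Mukaiyama–Michael addition of the cis-decalin silyl enol ether 17 to methyl vinyl ketone. Enol ether 17 comes from octalone 16 and Me2CuLi/Me3SiCl, which sets C10; C9 follows in the Michael step.
3. Ring A is formed second, by ring-closing metathesis of the C10 vinyl and C4 allyl groups of 14.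
4. The quaternary C4 is set by two convex-face alkylations of the cis-fused lactone 7. This temporary ring comes from an oxa-Michael closure of 5 and is opened again by E1cB elimination.
5. Ring B is formed first, by an enamine-catalysed Michael addition of 1 to methyl vinyl ketone (sets C5) followed by aldol condensation.

**Assumption:** the SMILES is read literally as 4S,5R,9R,10S,13R (labdane atom numbers, used throughout). This is a cis-fused decalin with H5, the C10 methyl, the C4 methyl and the C9 side chain on one face, and the C4 carboxyl on the other.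

## Route

Step 1
Reactants: 1 methyl 4-oxobutanoate; 2 methyl vinyl ketone
Product: 3 methyl (3S)-3-formyl-6-oxoheptanoate
Conditions: (S)-2-[methoxy(diphenyl)methyl]pyrrolidine (5 mol %), ethyl 3,4-dihydroxybenzoate (20 mol %), neat, 4 °C, 36 h
Reagents that add atoms: none
Why: Enamine-catalysed asymmetric Michael addition in which the CPh2(OMe) group shields one face of the E-enamine of 1, so 2 adds from the open face and sets C5 (S in 3).

Step 2
Reactants: 3 methyl (3S)-3-formyl-6-oxoheptanoate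
Product: 5 2-[(1S)-4-oxocyclohex-2-en-1-yl]acetic acid, via enone methyl ester 4 (not isolated)
Conditions: LiOH (3 equiv), i-PrOH/H2O, 0 °C to rt; then 1 M HCl to pH 2
Reagents that add atoms: lithium hydroxide, [Li+].[OH-]
Why: Intramolecular aldol condensation of the methyl ketone onto the aldehyde closes ring B, the same base saponifies the ester, and C5 survives because it is now only a gamma position of the enone.

Step 3
Reactants: 5 2-[(1S)-4-oxocyclohex-2-en-1-yl]acetic acid
Product: 6 (3aS,7aS)-hexahydro-1-benzofuran-2,6-dione (cis-fused keto lactone)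
Conditions: p-TsOH·H2O (10 mol %), CH2Cl2, rt
Reagents that add atoms: none
Why: Acid-catalysed intramolecular oxa-Michael addition in which the two-atom tether reaches C10 only from its own face, so the gamma-lactone is cis-fused and C10 follows from C5.

Step 4
Reactants: 6 (3aS,7aS)-hexahydro-1-benzofuran-2,6-dione
Product: 7 (3aS,7aS)-hexahydrospiro[1-benzofuran-6,2'-[1,3]dioxolan]-2-one
Conditions: Me3SiOCH2CH2OSiMe3 (1.5 equiv), Me3SiOTf (5 mol %), CH2Cl2, −78 to −20 °C; pyridine quench
Reagents that add atoms: 1,2-bis(trimethylsilyloxy)ethane, C[Si](C)(C)OCCO[Si](C)(C)C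
Why: Noyori ketalisation under aprotic low-temperature conditions masks the ketone, so the beta-acyloxy ketone cannot eliminate when the lactone is enolised.

Step 5
Reactants: 7 (3aS,7aS)-hexahydrospiro[1-benzofuran-6,2'-[1,3]dioxolan]-2-one
Product: 8 (3S,3aS,7aS)-3-methylhexahydrospiro[1-benzofuran-6,2'-[1,3]dioxolan]-2-one
Conditions: LiN(iPr)2 (1.1 equiv), THF, −78 °C; MeI, −78 to −40 °C
Reagents that add atoms: iodomethane, CI
Why: Lactone enolate alkylation (SN2) from the convex face of the cis-fused bicycle, creating a centre that is flattened again in step 6.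

Step 6
Reactants: 8 (3S,3aS,7aS)-3-methylhexahydrospiro[1-benzofuran-6,2'-[1,3]dioxolan]-2-one
Product: 9 (3S,3aS,7aS)-3-allyl-3-methylhexahydrospiro[1-benzofuran-6,2'-[1,3]dioxolan]-2-one
Conditions: LiN(iPr)2 (1.3 equiv), THF/DMPU, −78 to −40 °C; allyl bromide, −78 to −20 °C
Reagents that add atoms: allyl bromide, C=CCBr
Why: In this second enolate alkylation the electrophile again enters on the convex face, syn to H5 and anti to C6, which fixes the quaternary C4 (S) with allyl cis to H5 and methyl on the concave face.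

Step 7
Reactants: 9 (3S,3aS,7aS)-3-allyl-3-methylhexahydrospiro[1-benzofuran-6,2'-[1,3]dioxolan]-2-one
Product: 11 (2S)-2-methyl-2-[(1R)-4-oxocyclohex-2-en-1-yl]pent-4-enoic acid, via keto lactone 10 (not isolated)
Conditions: 1 M HCl, THF, rt; then DBU (2.5 equiv), CH2Cl2, 0 °C to rt; cold citric acid work-up, used at once
Reagents that add atoms: water, O
Why: Acetal hydrolysis followed by E1cB elimination of the beta-carboxylate regenerates the enone without touching C4 or C5.

Step 8
Reactants: 11 (2S)-2-methyl-2-[(1R)-4-oxocyclohex-2-en-1-yl]pent-4-enoic acid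
Product: 12 2-(trimethylsilyl)ethyl (2S)-2-methyl-2-[(1R)-4-oxocyclohex-2-en-1-yl]pent-4-enoate
Conditions: Me3SiCH2CH2OH, PPh3, DIAD, THF, 0 °C to rt
Reagents that add atoms: 2-(trimethylsilyl)ethanol, C[Si](C)(C)CCO
Why: In the Mitsunobu esterification the hindered carboxylate is the nucleophile toward the activated primary alcohol, so crowding at C4 does not slow the reaction.

Step 9
Reactants: 12 2-(trimethylsilyl)ethyl (2S)-2-methyl-2-[(1R)-4-oxocyclohex-2-en-1-yl]pent-4-enoate
Product: 13 2-(trimethylsilyl)ethyl (2S)-2-[(1R,2S)-2-ethenyl-4-(trimethylsilyloxy)cyclohex-3-en-1-yl]-2-methylpent-4-enoate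
Conditions: CH2=CHMgBr (1.5 equiv), CuBr·SMe2 (15 mol %), Me3SiCl (2.5 equiv), DMPU, THF, −78 °C; Et3N, cold NaHCO3 work-up
Reagents that add atoms: vinylmagnesium bromide, C=C[Mg]Br; chlorotrimethylsilane, C[Si](C)(C)Cl
Why: Copper-catalysed conjugate addition with in situ silylation gives the C8–C9 enol ether regiospecifically, and the new C10 centre (vinyl anti to the C5 substituent) is erased in step 10.

Step 10
Reactants: 13 2-(trimethylsilyl)ethyl (2S)-2-[(1R,2S)-2-ethenyl-4-(trimethylsilyloxy)cyclohex-3-en-1-yl]-2-methylpent-4-enoate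
Product: 14 2-(trimethylsilyl)ethyl (2S)-2-[(1R)-2-ethenyl-4-oxocyclohex-2-en-1-yl]-2-methylpent-4-enoate
Conditions: Pd(OAc)2 (1.05 equiv), MeCN, rt
Reagents that add atoms: none
Why: Saegusa–Ito oxidation, in which the palladium enolate loses H10 by beta-hydride elimination, returns the enone with the vinyl group on C10.

Step 11
Reactants: 14 2-(trimethylsilyl)ethyl (2S)-2-[(1R)-2-ethenyl-4-oxocyclohex-2-en-1-yl]-2-methylpent-4-enoate
Product: 15 2-(trimethylsilyl)ethyl (1S,8aR)-1-methyl-6-oxo-1,2,6,7,8,8a-hexahydronaphthalene-1-carboxylate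
Conditions: second-generation Grubbs catalyst RuCl2(=CHPh)(PCy3)(H2IMes) (3 mol %), CH2Cl2 (5 mM), reflux
Reagents that add atoms: none
Why: Ring-closing metathesis of the allyl and vinyl groups closes ring A as a six-membered ring and is driven by loss of ethene.

Step 12
Reactants: 15 2-(trimethylsilyl)ethyl (1S,8aR)-1-methyl-6-oxo-1,2,6,7,8,8a-hexahydronaphthalene-1-carboxylate
Product: 16 2-(trimethylsilyl)ethyl (1S,8aR)-1-methyl-6-oxo-1,2,3,4,6,7,8,8a-octahydronaphthalene-1-carboxylate
Conditions: H2 (1 atm), RhCl(PPh3)3 (5 mol %), toluene/EtOH, rt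
Reagents that add atoms: none
Why: Homogeneous hydrogenation with Wilkinson's catalyst saturates the disubstituted C1=C2 bond of the dienone and leaves the trisubstituted C9=C10 enone bond.

Step 13
Reactants: 16 2-(trimethylsilyl)ethyl (1S,8aR)-1-methyl-6-oxo-1,2,3,4,6,7,8,8a-octahydronaphthalene-1-carboxylate
Product: 17 2-(trimethylsilyl)ethyl (1S,4aR,8aR)-1,4a-dimethyl-6-(trimethylsilyloxy)-1,2,3,4,4a,7,8,8a-octahydronaphthalene-1-carboxylate (cis-fused)
Conditions: Me2CuLi (from MeLi and CuI, 3 equiv), Me3SiCl (5 equiv), Et2O/THF, −78 to −30 °C; Et3N, cold NaHCO3 work-up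
Reagents that add atoms: lithium dimethylcuprate, [Li+].C[Cu-]C; chlorotrimethylsilane, C[Si](C)(C)Cl
Why: In this cuprate conjugate addition the axial C4 ester blocks the face anti to H5, so methyl adds syn to H5 (anti to C4) to give the cis-decalin at C10, and the enolate is trapped regiospecifically at C8–C9.

Step 14
Reactants: 17 2-(trimethylsilyl)ethyl (1S,4aR,8aR)-1,4a-dimethyl-6-(trimethylsilyloxy)-1,2,3,4,4a,7,8,8a-octahydronaphthalene-1-carboxylate; 2 methyl vinyl ketone
Product: 18 2-(trimethylsilyl)ethyl (1S,4aR,5S,8aR)-1,4a-dimethyl-6-oxo-5-(3-oxobutyl)decahydronaphthalene-1-carboxylate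
Conditions: TiCl4 (1.1 equiv), 2 (1.5 equiv), CH2Cl2, −78 °C, 1 h; aq NaHCO3 quench at −78 °C
Reagents that add atoms: none
Why: In the intermolecular Mukaiyama–Michael addition the activated enone is attacked by C9 on the convex face, axially and anti to the C10–C1 bond, which places C11 cis to the C10 methyl and H5, and the non-basic low-temperature conditions preserve this kinetic epimer.

Step 15
Reactants: 18 2-(trimethylsilyl)ethyl (1S,4aR,5S,8aR)-1,4a-dimethyl-6-oxo-5-(3-oxobutyl)decahydronaphthalene-1-carboxylate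
Product: 19 2-(trimethylsilyl)ethyl (1S,4aR,5S,8aR)-5-[(3E)-5-methoxy-3-methyl-5-oxopent-3-en-1-yl]-1,4a-dimethyl-6-oxodecahydronaphthalene-1-carboxylate
Conditions: (MeO)2P(O)CH2CO2Me (2 equiv), NaH (1.9 equiv), THF, 0 °C to rt; Z isomer removed by chromatography
Reagents that add atoms: trimethyl phosphonoacetate, COC(=O)CP(=O)(OC)OC
Why: Horner–Wadsworth–Emmons olefination selects the unhindered methyl ketone over the C8 ketone next to the substituted C9, gives mainly the E-enoate, and uses an anion too weakly basic to enolise toward the hindered C9–H.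

Step 16
Reactants: 19 2-(trimethylsilyl)ethyl (1S,4aR,5S,8aR)-5-[(3E)-5-methoxy-3-methyl-5-oxopent-3-en-1-yl]-1,4a-dimethyl-6-oxodecahydronaphthalene-1-carboxylate
Product: 20 2-(trimethylsilyl)ethyl (1S,4aS,5R,8aR)-5-[(3E)-5-methoxy-3-methyl-5-oxopent-3-en-1-yl]-1,4a-dimethyl-6-methylidenedecahydronaphthalene-1-carboxylate
Conditions: Zn/CH2Br2/TiCl4 (reagent preformed in THF), CH2Cl2, 0 °C to rt
Reagents that add atoms: dibromomethane, BrCBr
Why: Takai–Lombardo methylenation uses a non-basic gem-dimetallic reagent that converts the hindered enolisable ketone into the exocyclic alkene without epimerising C9 and leaves both esters alone.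

Step 17
Reactants: 20 2-(trimethylsilyl)ethyl (1S,4aS,5R,8aR)-5-[(3E)-5-methoxy-3-methyl-5-oxopent-3-en-1-yl]-1,4a-dimethyl-6-methylidenedecahydronaphthalene-1-carboxylate
Product: 21 2-(trimethylsilyl)ethyl (1S,4aS,5R,8aR)-5-[(3R)-5-methoxy-3-methyl-5-oxopentyl]-1,4a-dimethyl-6-methylidenedecahydronaphthalene-1-carboxylate
Conditions: Cu(OAc)2 (3 mol %), (S)-DTBM-SEGPHOS (3.3 mol %), (EtO)2MeSiH (3 equiv), t-BuOH (3 equiv), toluene, 0 °C
Reagents that add atoms: none
Why: Copper hydride-catalysed asymmetric conjugate reduction must deliver hydride to the Si face of C13 of the geometrically pure E-enoate to give 13R (the (S) ligand is assigned from recalled analogies and should be confirmed on a model enoate), while the unactivated 1,1-disubstituted alkene does not react at 0 °C.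

Step 18
Reactants: 21 2-(trimethylsilyl)ethyl (1S,4aS,5R,8aR)-5-[(3R)-5-methoxy-3-methyl-5-oxopentyl]-1,4a-dimethyl-6-methylidenedecahydronaphthalene-1-carboxylate
Product: 22 (1S,4aS,5R,8aR)-5-[(3R)-5-methoxy-3-methyl-5-oxopentyl]-1,4a-dimethyl-6-methylidenedecahydronaphthalene-1-carboxylic acid (target)
Conditions: Bu4NF (3 equiv), THF, rt; dilute HCl work-up (pH 3–4)
Reagents that add atoms: none
Why: Fluoride attack at silicon triggers beta-elimination of the 2-(trimethylsilyl)ethyl ester far from the hindered carbonyl, freeing the C4 acid while the methyl ester and the alkene stay intact.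

## Compound list

1 | methyl 4-oxobutanoate | COC(=O)CCC=O | starting material
2 | methyl vinyl ketone | C=CC(C)=O | starting material
3 | methyl (3S)-3-formyl-6-oxoheptanoate | CC(=O)CC[C@@H](CC(=O)OC)C=O | intermediate
4 | methyl 2-[(1S)-4-oxocyclohex-2-en-1-yl]acetate | O=C1CC[C@@H](CC(=O)OC)C=C1 | intermediate
5 | 2-[(1S)-4-oxocyclohex-2-en-1-yl]acetic acid | O=C1CC[C@@H](CC(=O)O)C=C1 | intermediate
6 | (3aS,7aS)-hexahydro-1-benzofuran-2,6-dione | O=C1CC[C@@H]2[C@H](C1)OC(=O)C2 | intermediate
7 | (3aS,7aS)-hexahydrospiro[1-benzofuran-6,2'-[1,3]dioxolan]-2-one | C13(OCCO3)CC[C@@H]2[C@H](C1)OC(=O)C2 | intermediate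
8 | (3S,3aS,7aS)-3-methylhexahydrospiro[1-benzofuran-6,2'-[1,3]dioxolan]-2-one | C13(OCCO3)CC[C@@H]2[C@H](C1)OC(=O)[C@H]2C | intermediate
9 | (3S,3aS,7aS)-3-allyl-3-methylhexahydrospiro[1-benzofuran-6,2'-[1,3]dioxolan]-2-one | C13(OCCO3)CC[C@@H]2[C@H](C1)OC(=O)[C@@]2(C)CC=C | intermediate
10 | (3S,3aS,7aS)-3-allyl-3-methylhexahydro-1-benzofuran-2,6-dione | O=C1CC[C@@H]2[C@H](C1)OC(=O)[C@@]2(C)CC=C | intermediate
11 | (2S)-2-methyl-2-[(1R)-4-oxocyclohex-2-en-1-yl]pent-4-enoic acid | O=C1CC[C@@H]([C@](C)(CC=C)C(=O)O)C=C1 | intermediate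
12 | 2-(trimethylsilyl)ethyl (2S)-2-methyl-2-[(1R)-4-oxocyclohex-2-en-1-yl]pent-4-enoate | O=C1CC[C@@H]([C@](C)(CC=C)C(=O)OCC[Si](C)(C)C)C=C1 | intermediate
13 | 2-(trimethylsilyl)ethyl (2S)-2-[(1R,2S)-2-ethenyl-4-(trimethylsilyloxy)cyclohex-3-en-1-yl]-2-methylpent-4-enoate | C[Si](C)(C)OC1=C[C@@H](C=C)[C@@H](CC1)[C@](C)(CC=C)C(=O)OCC[Si](C)(C)C | intermediate
14 | 2-(trimethylsilyl)ethyl (2S)-2-[(1R)-2-ethenyl-4-oxocyclohex-2-en-1-yl]-2-methylpent-4-enoate | O=C1CC[C@@H]([C@](C)(CC=C)C(=O)OCC[Si](C)(C)C)C(C=C)=C1 | intermediate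
15 | 2-(trimethylsilyl)ethyl (1S,8aR)-1-methyl-6-oxo-1,2,6,7,8,8a-hexahydronaphthalene-1-carboxylate | O=C1CC[C@@H]2C(C=CC[C@]2(C)C(=O)OCC[Si](C)(C)C)=C1 | intermediate
16 | 2-(trimethylsilyl)ethyl (1S,8aR)-1-methyl-6-oxo-1,2,3,4,6,7,8,8a-octahydronaphthalene-1-carboxylate | O=C1CC[C@@H]2C(CCC[C@]2(C)C(=O)OCC[Si](C)(C)C)=C1 | intermediate
17 | 2-(trimethylsilyl)ethyl (1S,4aR,8aR)-1,4a-dimethyl-6-(trimethylsilyloxy)-1,2,3,4,4a,7,8,8a-octahydronaphthalene-1-carboxylate | C[Si](C)(C)OC1=C[C@]2(C)CCC[C@](C)(C(=O)OCC[Si](C)(C)C)[C@@H]2CC1 | intermediate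
18 | 2-(trimethylsilyl)ethyl (1S,4aR,5S,8aR)-1,4a-dimethyl-6-oxo-5-(3-oxobutyl)decahydronaphthalene-1-carboxylate | O=C1CC[C@@H]2[C@@](C)(CCC[C@]2(C)C(=O)OCC[Si](C)(C)C)[C@@H]1CCC(C)=O | intermediate
19 | 2-(trimethylsilyl)ethyl (1S,4aR,5S,8aR)-5-[(3E)-5-methoxy-3-methyl-5-oxopent-3-en-1-yl]-1,4a-dimethyl-6-oxodecahydronaphthalene-1-carboxylate | O=C1CC[C@@H]2[C@@](C)(CCC[C@]2(C)C(=O)OCC[Si](C)(C)C)[C@@H]1CC/C(C)=C/C(=O)OC | intermediate
20 | 2-(trimethylsilyl)ethyl (1S,4aS,5R,8aR)-5-[(3E)-5-methoxy-3-methyl-5-oxopent-3-en-1-yl]-1,4a-dimethyl-6-methylidenedecahydronaphthalene-1-carboxylate | C=C1CC[C@@H]2[C@@](C)(CCC[C@]2(C)C(=O)OCC[Si](C)(C)C)[C@@H]1CC/C(C)=C/C(=O)OC | intermediate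
21 | 2-(trimethylsilyl)ethyl (1S,4aS,5R,8aR)-5-[(3R)-5-methoxy-3-methyl-5-oxopentyl]-1,4a-dimethyl-6-methylidenedecahydronaphthalene-1-carboxylate | C=C1CC[C@@H]2[C@@](C)(CCC[C@]2(C)C(=O)OCC[Si](C)(C)C)[C@@H]1CC[C@@H](C)CC(=O)OC | intermediate
22 | (1S,4aS,5R,8aR)-5-[(3R)-5-methoxy-3-methyl-5-oxopentyl]-1,4a-dimethyl-6-methylidenedecahydronaphthalene-1-carboxylic acid | C=C1CC[C@@H]2[C@@](C)(CCC[C@]2(C)C(=O)O)[C@@H]1CC[C@@H](C)CC(=O)OC | target

## Step count and risk assessment

Total step count: 18. Longest linear sequence: 18.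

**Step 3.** The oxa-Michael lactonisation is an equilibrium and may stop short or revert during ketalisation. The fallback sets out from 5 and comes back at 6.
- Luche reduction (NaBH4, CeCl3, MeOH) gives the allylic alcohol acid F1.
- Iodolactonisation (I2, NaHCO3, MeCN/H2O) closes the same cis-fused ring irreversibly by anti addition to give the iodo lactone F2.
- Radical deiodination (Bu3SnH, AIBN, toluene, 80 °C) gives the hydroxy lactone F3.
- Dess–Martin oxidation under neutral conditions delivers 6.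

**Step 14.** C9 is a neopentyl-type nucleophile, methyl vinyl ketone can polymerise on TiCl4, and the silyl ester sees a strong Lewis acid. The fallback sets out from 16 and comes back at 18.
- Me2CuLi is added as in step 13 but without Me3SiCl.
- The regiospecific enolate is intercepted directly by 3-(trimethylsilyl)but-3-en-2-one in an anionic Michael addition. The silyl group stabilises the adduct anion and stops oligomerisation, giving the alpha-silyl diketone F4.
- Protodesilylation of F4 with aqueous oxalic acid on silica gives 18.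

**Step 17.** The configuration at C13 rests on catalyst control far from the ring stereocentres, on the E purity of 20, and on an (S)-ligand assignment made from recalled analogies rather than a confirmed precedent. The fallback sets out from 19 and comes back at 21.
- The enoate is reduced before the exocyclic alkene exists, by asymmetric hydrogenation (H2, 50 bar, [Ir(cod)(tBu-PHOX)]BArF, CH2Cl2). The ligand antipode is chosen for Si-face delivery at C13, and the product is the saturated keto diester F5.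
- The C13 epimers can be separated at this ketone stage.
- Methylenation of F5 under the conditions of step 16 gives 21.

## Further compounds

F1 | step 3 | 2-[(1S)-4-hydroxycyclohex-2-en-1-yl]acetic acid (carbinol epimers) | OC1CC[C@@H](CC(=O)O)C=C1
F2 | step 3 | cis-fused 6-hydroxy-7-iodohexahydro-1-benzofuran-2(3H)-one, iodine anti to the lactone oxygen | OC1CC[C@@H]2[C@H]([C@@H]1I)OC(=O)C2
F3 | step 3 | cis-fused 6-hydroxyhexahydro-1-benzofuran-2(3H)-one | OC1CC[C@@H]2[C@H](C1)OC(=O)C2
F4 | step 14 | 2-(trimethylsilyl)ethyl (1S,4aR,5S,8aR)-1,4a-dimethyl-6-oxo-5-[3-oxo-2-(trimethylsilyl)butyl]decahydronaphthalene-1-carboxylate | O=C1CC[C@@H]2[C@@](C)(CCC[C@]2(C)C(=O)OCC[Si](C)(C)C)[C@@H]1CC([Si](C)(C)C)C(C)=O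
F5 | step 17 | 2-(trimethylsilyl)ethyl (1S,4aR,5S,8aR)-5-[(3R)-5-methoxy-3-methyl-5-oxopentyl]-1,4a-dimethyl-6-oxodecahydronaphthalene-1-carboxylate | O=C1CC[C@@H]2[C@@](C)(CCC[C@]2(C)C(=O)OCC[Si](C)(C)C)[C@@H]1CC[C@@H](C)CC(=O)OC
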